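**Plan**
- Retrosynthesis: remove the silyl and tert-butyl groups; open the pyran at O2–C3 (the C1 hydroxyl closing oxidatively onto the C3=C4 alkene of a dienone); open the carbocycle at C8–C8a and C4a–C4 in one operation; then cut the C6 ester (acyl–O), C6–C7 (crotylation) and C5–C4a (acetylide + oxirane).
- Feature used: in the carbocycle the tetrasubstituted C4a=C8a alkene holds the C8 carbonyl carbon on C8a and the alkenyl carbon C4 on C4a, trans to each other. This is the imprint of an aldehyde carbon and an alkenyl group adding to opposite faces of the triple bond of a 5-alkynal.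
- Forward: the chain is built linearly (propargyl silyl ether + oxirane, crotylation, aroylation, ozonolysis). The carbocycle forms first, in the palladium-catalysed cyclisation that also joins the side-chain boronic acid. The pyran forms second, after C8 oxidation and C1 desilylation; deprotection follows.
- Stereochemistry: C6 and C7 arise together in one catalyst-controlled anti-crotylation and are not touched again (the aryl ester is put on with retention before ring formation). The C8 carbinol of the key step is oxidised away.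

Key step: step 7

Assumption: the (S)-SEGPHOS-derived iridium catalyst is taken to give the (3S,4R) anti adduct 6; if the sense of induction is the opposite one, the (R) ligand is used and nothing else changes.

Abbreviations: TBS = tert-butyldimethylsilyl, TBSO = tert-butyldimethylsilyloxy, DMP = Dess–Martin periodinane, CSA = camphor-10-sulfonic acid, PMB = 4-methoxybenzyl. Atom numbers C1–C8a are those of the 1H-isochromene core of the target.

**Step 1**
Reactants: 1 tert-butyldimethyl(prop-2-yn-1-yloxy)silane; 2 oxirane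
Product: 4 5-(TBSO)pent-3-yn-1-ol, via lithium acetylide 3 (not isolated)
Conditions: n-BuLi, THF, −78 °C; then 2, BF3·OEt2, −78 °C; H2O
Reagents that add atoms: none
Why: BF3-promoted opening of an epoxide by a lithium acetylide is a standard two-carbon homologation of terminal alkynes and forms the C5–C4a bond without disturbing the propargylic silyl ether.

**Step 2**
Reactants: 4 5-(TBSO)pent-3-yn-1-ol; 5 but-3-en-2-yl acetate (racemic, 2 equiv)
Product: 6 (3S,4R)-8-(TBSO)-3-methyloct-1-en-6-yn-4-ol
Conditions: [Ir(cod)Cl]2 (2.5 mol%), (S)-SEGPHOS (5 mol%), 4-cyano-3-nitrobenzoic acid (10 mol%), Cs2CO3 (20 mol%), THF, 80 °C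
Reagents that add atoms: none
Why: In this iridium-catalysed transfer-hydrogenative carbonyl crotylation the cyclometallated iridium complex dehydrogenates the primary alcohol and the aldehyde is trapped at once by the (E)-σ-crotyliridium species in a closed chair transition state, so the anti C6/C7 relationship follows from the crotyl geometry and the absolute configuration from the SEGPHOS ligand, while the isomerisation-prone β,γ-ynal never accumulates.

**Step 3**
Reactants: 7 orsellinic acid
Product: 8 tert-butyldimethylsilyl 2,4-bis(TBSO)-6-methylbenzoate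
Conditions: TBSCl (3.6 equiv), imidazole, DMF, 23 → 50 °C
Reagents that add atoms: tert-butyldimethylsilyl chloride, CC(C)(C)[Si](C)(C)Cl
Why: Exhaustive silylation with a silyl chloride and imidazole masks both phenols and turns the acid into a silyl ester, the form that can be converted directly into the acid chloride.

**Step 4**
Reactants: 8 tert-butyldimethylsilyl 2,4-bis(TBSO)-6-methylbenzoate; 6 (3S,4R)-8-(TBSO)-3-methyloct-1-en-6-yn-4-ol
Product: 10 (3S,4R)-8-(TBSO)-3-methyloct-1-en-6-yn-4-yl 2,4-bis(TBSO)-6-methylbenzoate, via aroyl chloride 9 (not isolated)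
Conditions: (COCl)2, DMF (cat.), CH2Cl2, 0 → 23 °C, evaporate; then 6, pyridine, DMAP (cat.), CH2Cl2, 23 → 40 °C
Reagents that add atoms: none
Why: Oxalyl chloride with catalytic DMF converts a silyl ester into the acid chloride under neutral conditions (no HCl, so the aryl silyl ethers survive), and DMAP-catalysed acylation, the way hindered 2,6-disubstituted benzoates are made, esterifies the C6 hydroxyl with retention because its C–O bond is not broken.

**Step 5**
Reactants: 10 (3S,4R)-8-(TBSO)-3-methyloct-1-en-6-yn-4-yl 2,4-bis(TBSO)-6-methylbenzoate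
Product: 12 (2R,3R)-7-(TBSO)-2-methyl-1-oxohept-5-yn-3-yl 2,4-bis(TBSO)-6-methylbenzoate, via ozonide 11 (not isolated)
Conditions: O3, CH2Cl2, −78 °C (Sudan Red 7B end point); then PPh3, −78 → 23 °C
Reagents that add atoms: ozone, [O-][O+]=O
Why: In this ozonolysis with reductive work-up ozone attacks the monosubstituted alkene far faster than the internal alkyne or the ester-deactivated arene, and PPh3 reduces the ozonide under neutral anhydrous conditions, so the α-stereocentre and the β-aroyloxy group of the aldehyde see neither acid nor base.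

**Step 6**
Reactants: 13 tert-butyl pent-4-ynoate
Product: 15 (E)-(5-tert-butoxy-5-oxopent-1-en-1-yl)boronic acid, via catechol boronate 14 (not isolated)
Conditions: catecholborane (1.1 equiv), neat, 70 °C; then H2O, 23 °C
Reagents that add atoms: catecholborane, B1Oc2ccccc2O1; water, O
Why: Hydroboration of a terminal alkyne with catecholborane is a syn, anti-Markovnikov addition that gives the (E)-alkenylboronate, which water hydrolyses to the boronic acid without touching the tert-butyl ester.

**Step 7**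
Reactants: 12 (2R,3R)-7-(TBSO)-2-methyl-1-oxohept-5-yn-3-yl 2,4-bis(TBSO)-6-methylbenzoate; 15 (E)-(5-tert-butoxy-5-oxopent-1-en-1-yl)boronic acid (1.5 equiv)
Product: 16 tert-butyl (E)-5-[(3S,4S,5R)-5-{[2,4-bis(TBSO)-6-methylbenzoyl]oxy}-2-(TBSO-methyl)-3-hydroxy-4-methylcyclohex-1-en-1-yl]pent-4-enoate
Conditions: Pd(PPh3)4 (5 mol%), degassed MeOH, 65 °C
Reagents that add atoms: none
Why: Zerovalent palladium bound to the alkyne makes it nucleophilic, and C8a attacks the methanol-activated aldehyde carbon C8 on the face opposite to the metal (anti-Wacker-type oxidative addition), giving a cyclohexenyl complex of divalent palladium with the metal on C4a; transfer of the alkenyl group from boron to palladium, which the palladium alkoxide permits without added base, and reductive elimination then form C4a–C4 as a net trans addition. The closest known reaction type is the palladium-catalysed trans-selective arylative and alkenylative cyclisation of 5-alkynals with boronic acids. The one ring closed is the carbocycle, in a six-membered closure that is endo with respect to the alkyne (both alkyne carbons end up in the ring) and exo with respect to the carbonyl. The only new stereocentre, the C8 carbinol, is under substrate control (attack on the aldehyde face away from the C7 methyl is expected, placing the hydroxyl trans to it) and is removed by the next oxidation, so either epimer serves. The step needs endo over exo closure, trans over cis addition and an intact C7–H and C6 ester: the three-atom tether of the 5-alkynal together with the PPh3 ligand favours the endo, trans pathway, the ring itself fixes the geometry of the tetrasubstituted alkene, and the base-free neutral medium protects the α-stereocentre and the β-aroyloxy group.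

**Step 8**
Reactants: 16 tert-butyl (E)-5-[(3S,4S,5R)-5-{[2,4-bis(TBSO)-6-methylbenzoyl]oxy}-2-(TBSO-methyl)-3-hydroxy-4-methylcyclohex-1-en-1-yl]pent-4-enoate
Product: 17 tert-butyl (E)-5-[(4R,5R)-5-{[2,4-bis(TBSO)-6-methylbenzoyl]oxy}-2-(TBSO-methyl)-4-methyl-3-oxocyclohex-1-en-1-yl]pent-4-enoate
Conditions: DMP, CH2Cl2, 0 → 23 °C
Reagents that add atoms: none
Why: Dess–Martin oxidation converts the hindered allylic alcohol (either C8 epimer) into the conjugated dienone under non-basic conditions, so the new β-aroyloxy ketone should not eliminate and C7 should not epimerise.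

**Step 9**
Reactants: 17 tert-butyl (E)-5-[(4R,5R)-5-{[2,4-bis(TBSO)-6-methylbenzoyl]oxy}-2-(TBSO-methyl)-4-methyl-3-oxocyclohex-1-en-1-yl]pent-4-enoate
Product: 18 tert-butyl (E)-5-[(4R,5R)-5-{[2,4-bis(TBSO)-6-methylbenzoyl]oxy}-2-(hydroxymethyl)-4-methyl-3-oxocyclohex-1-en-1-yl]pent-4-enoate
Conditions: CSA (10 mol%), MeOH/CH2Cl2 (1:1), 0 °C; NaHCO3 quench
Reagents that add atoms: none
Why: Acid-catalysed methanolysis (desilylation) cleaves a primary alkyl TBS ether much faster than aryl TBS ethers, which are the acid-stable kind of silyl ether, and leaves the tert-butyl ester and the dienone untouched at 0 °C.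

**Step 10**
Reactants: 18 tert-butyl (E)-5-[(4R,5R)-5-{[2,4-bis(TBSO)-6-methylbenzoyl]oxy}-2-(hydroxymethyl)-4-methyl-3-oxocyclohex-1-en-1-yl]pent-4-enoate
Product: 19 (6R,7R)-3-(3-tert-butoxy-3-oxopropyl)-7-methyl-8-oxo-5,6,7,8-tetrahydro-1H-isochromen-6-yl 2,4-bis(TBSO)-6-methylbenzoate
Conditions: Pd(OAc)2 (1.1 equiv), DMSO/THF (1:1), 23 °C
Reagents that add atoms: none
Why: Proposed new method: Pd(OAc)2 should bind the C3=C4 alkene of the dienone, the C1 hydroxyl should add to C3 (the electrophilic δ-carbon) anti to the metal in a 6-endo-trig oxypalladation, and the resulting palladium dienolate, which holds the C3 hydrogen cis to the metal on the new ring, should undergo syn β-hydride elimination to the C3=C4 enol ether with release of zerovalent palladium and AcOH; the closest known reaction type is the Wacker-type oxidative cyclisation of β-hydroxy enones to 2,3-dihydro-4H-pyran-4-ones and of 2-alkenylbenzoic acids to isocoumarins by salts of divalent palladium, of which this is the vinylogous case.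

**Step 11**
Reactants: 19 (6R,7R)-3-(3-tert-butoxy-3-oxopropyl)-7-methyl-8-oxo-5,6,7,8-tetrahydro-1H-isochromen-6-yl 2,4-bis(TBSO)-6-methylbenzoate
Product: 20 3-[(6R,7R)-6-{[2,4-bis(TBSO)-6-methylbenzoyl]oxy}-7-methyl-8-oxo-5,6,7,8-tetrahydro-1H-isochromen-3-yl]propanoic acid
Conditions: TFA/CH2Cl2 (1:4), 0 °C; co-evaporation with toluene
Reagents that add atoms: none
Why: Acidolysis of a tert-butyl ester (loss of isobutene) is fast in TFA, in which aryl silyl ethers and the hindered aryl ester persist and the doubly vinylogous ester of the bicyclic core should only be protonated reversibly on oxygen.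

**Step 12**
Reactants: 20 3-[(6R,7R)-6-{[2,4-bis(TBSO)-6-methylbenzoyl]oxy}-7-methyl-8-oxo-5,6,7,8-tetrahydro-1H-isochromen-3-yl]propanoic acid
Product: 21 3-[(6R,7R)-6-(2,4-dihydroxy-6-methylbenzoyloxy)-7-methyl-8-oxo-5,6,7,8-tetrahydro-1H-isochromen-3-yl]propanoic acid (CNP0601844.1)
Conditions: HF·pyridine, pyridine, THF, 0 → 23 °C
Reagents that add atoms: none
Why: Fluoride-mediated desilylation with pyridine-buffered HF·pyridine frees both phenols under mildly acidic conditions and avoids the basic fluoride sources that could trigger β-elimination of the aroyloxy group next to the ketone.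

**Compound list**
1 | tert-butyldimethyl(prop-2-yn-1-yloxy)silane | C#CCO[Si](C)(C)C(C)(C)C | starting material
2 | oxirane | C1CO1 | starting material
3 | lithium acetylide of 1 (formed in situ) | [Li]C#CCO[Si](C)(C)C(C)(C)C | intermediate
4 | 5-(TBSO)pent-3-yn-1-ol | OCCC#CCO[Si](C)(C)C(C)(C)C | intermediate
5 | but-3-en-2-yl acetate (racemic) | CC(OC(C)=O)C=C | starting material
6 | (3S,4R)-8-(TBSO)-3-methyloct-1-en-6-yn-4-ol | C=C[C@H](C)[C@H](O)CC#CCO[Si](C)(C)C(C)(C)C | intermediate
7 | orsellinic acid (2,4-dihydroxy-6-methylbenzoic acid) | Cc1cc(O)cc(O)c1C(=O)O | starting material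
8 | tert-butyldimethylsilyl 2,4-bis(TBSO)-6-methylbenzoate | Cc1cc(O[Si](C)(C)C(C)(C)C)cc(O[Si](C)(C)C(C)(C)C)c1C(=O)O[Si](C)(C)C(C)(C)C | intermediate
9 | 2,4-bis(TBSO)-6-methylbenzoyl chloride (formed in situ) | Cc1cc(O[Si](C)(C)C(C)(C)C)cc(O[Si](C)(C)C(C)(C)C)c1C(Cl)=O | intermediate
10 | (3S,4R)-8-(TBSO)-3-methyloct-1-en-6-yn-4-yl 2,4-bis(TBSO)-6-methylbenzoate | C=C[C@H](C)[C@H](OC(=O)c1c(C)cc(O[Si](C)(C)C(C)(C)C)cc1O[Si](C)(C)C(C)(C)C)CC#CCO[Si](C)(C)C(C)(C)C | intermediate
11 | 1,2,4-trioxolane (secondary ozonide) of 10, either configuration at the trioxolane carbon (formed in situ) | C1(OCOO1)[C@H](C)[C@H](OC(=O)c1c(C)cc(O[Si](C)(C)C(C)(C)C)cc1O[Si](C)(C)C(C)(C)C)CC#CCO[Si](C)(C)C(C)(C)C | intermediate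
12 | (2R,3R)-7-(TBSO)-2-methyl-1-oxohept-5-yn-3-yl 2,4-bis(TBSO)-6-methylbenzoate | O=C[C@H](C)[C@H](OC(=O)c1c(C)cc(O[Si](C)(C)C(C)(C)C)cc1O[Si](C)(C)C(C)(C)C)CC#CCO[Si](C)(C)C(C)(C)C | intermediate
13 | tert-butyl pent-4-ynoate | C#CCCC(=O)OC(C)(C)C | starting material
14 | tert-butyl (E)-5-(1,3,2-benzodioxaborol-2-yl)pent-4-enoate (formed in situ) | CC(C)(C)OC(=O)CC/C=C/B1Oc2ccccc2O1 | intermediate
15 | (E)-(5-tert-butoxy-5-oxopent-1-en-1-yl)boronic acid | OB(O)/C=C/CCC(=O)OC(C)(C)C | intermediate
16 | tert-butyl (E)-5-[(3S,4S,5R)-5-{[2,4-bis(TBSO)-6-methylbenzoyl]oxy}-2-(TBSO-methyl)-3-hydroxy-4-methylcyclohex-1-en-1-yl]pent-4-enoate | Cc1cc(O[Si](C)(C)C(C)(C)C)cc(O[Si](C)(C)C(C)(C)C)c1C(=O)O[C@@H]1CC(/C=C/CCC(=O)OC(C)(C)C)=C(CO[Si](C)(C)C(C)(C)C)[C@@H](O)[C@@H]1C | intermediate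
17 | tert-butyl (E)-5-[(4R,5R)-5-{[2,4-bis(TBSO)-6-methylbenzoyl]oxy}-2-(TBSO-methyl)-4-methyl-3-oxocyclohex-1-en-1-yl]pent-4-enoate | Cc1cc(O[Si](C)(C)C(C)(C)C)cc(O[Si](C)(C)C(C)(C)C)c1C(=O)O[C@@H]1CC(/C=C/CCC(=O)OC(C)(C)C)=C(CO[Si](C)(C)C(C)(C)C)C(=O)[C@@H]1C | intermediate
18 | tert-butyl (E)-5-[(4R,5R)-5-{[2,4-bis(TBSO)-6-methylbenzoyl]oxy}-2-(hydroxymethyl)-4-methyl-3-oxocyclohex-1-en-1-yl]pent-4-enoate | Cc1cc(O[Si](C)(C)C(C)(C)C)cc(O[Si](C)(C)C(C)(C)C)c1C(=O)O[C@@H]1CC(/C=C/CCC(=O)OC(C)(C)C)=C(CO)C(=O)[C@@H]1C | intermediate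
19 | (6R,7R)-3-(3-tert-butoxy-3-oxopropyl)-7-methyl-8-oxo-5,6,7,8-tetrahydro-1H-isochromen-6-yl 2,4-bis(TBSO)-6-methylbenzoate | Cc1cc(O[Si](C)(C)C(C)(C)C)cc(O[Si](C)(C)C(C)(C)C)c1C(=O)O[C@@H]1CC2=C(COC(CCC(=O)OC(C)(C)C)=C2)C(=O)[C@@H]1C | intermediate
20 | 3-[(6R,7R)-6-{[2,4-bis(TBSO)-6-methylbenzoyl]oxy}-7-methyl-8-oxo-5,6,7,8-tetrahydro-1H-isochromen-3-yl]propanoic acid | Cc1cc(O[Si](C)(C)C(C)(C)C)cc(O[Si](C)(C)C(C)(C)C)c1C(=O)O[C@@H]1CC2=C(COC(CCC(=O)O)=C2)C(=O)[C@@H]1C | intermediate
21 | 3-[(6R,7R)-6-(2,4-dihydroxy-6-methylbenzoyloxy)-7-methyl-8-oxo-5,6,7,8-tetrahydro-1H-isochromen-3-yl]propanoic acid | Cc1cc(O)cc(O)c1C(=O)O[C@@H]1CC2=C(COC(CCC(=O)O)=C2)C(=O)[C@@H]1C | target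

**Step count**
Total: 12 steps. Longest linear sequence: 10 steps (1, 2, 4, 5, 7, 8, 9, 10, 11, 12); steps 3 and 6 prepare the aroyl donor and the boronic acid.

**Steps most likely to fail**

Step 10 (Proposed new method). The palladium dienolate formed after oxypalladation may be protonated instead of losing hydride, so that only the non-oxidised cyclic ether forms. Hydride may also be lost toward C1, the primary allylic alcohol may be oxidised before it cyclises, or the carbocycle may be dehydrogenated. The fallback brings in the C3–C4 unit at the alkyne oxidation level, so that the pyran closes without an oxidant. It sets out from alkynal 12, which is cyclised in the alkynylative form of the same trans-selective palladium reaction with tert-butyl pent-4-ynoate 13 (Pd(PPh3)4, CuI, MeOH) to give the enynol tert-butyl 5-[(3S,4S,5R)-5-aroyloxy-2-(TBSO-methyl)-3-hydroxy-4-methylcyclohex-1-en-1-yl]pent-4-ynoate F1. DMP oxidation gives the enynone F2, and CSA in MeOH frees the primary alcohol to give the hydroxy enynone F3. A 6-endo-dig hydroalkoxylation (AuCl(PPh3)/AgOTf, CH2Cl2, 23 °C), of the kind that turns 2-alkynylbenzyl alcohols into 1H-isochromenes, then adds the hydroxyl to C3, the δ-carbon of the enynone, and the route is rejoined at 19.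

Step 7 (key step). The β-aroyloxy α-methyl aldehyde may lose the aroyloxy group by β-elimination or epimerise at C7 during the heating, before the alkyne attacks. The fallback puts the aryl ester on after the ring is made. It sets out from alcohol 6, which is protected (4-methoxybenzyl 2,2,2-trichloroacetimidate, Sc(OTf)3 cat., toluene, 0 °C) as the PMB ether F4. Ozonolysis as in step 5 gives the PMB-protected alkynal F5, and cyclisation with 15 under the conditions of step 7 gives the PMB-protected cyclohexenol F6. DMP then gives the PMB-protected dienone F7, and DDQ (CH2Cl2/pH 7 buffer, 0 °C) gives the β-hydroxy dienone F8. Acylation of F8 with aroyl chloride 9 (pyridine, DMAP) rejoins the route at 17.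

Step 2. The iridium hydride may add to the internal propargylic alkyne or divert it into a competing coupling, or the diastereo- and enantioselectivity may be eroded. The fallback uses stoichiometric reagent control on the preformed aldehyde. It sets out from alcohol 4, which is oxidised with DMP to 5-(TBSO)pent-3-ynal F9, used crude and cold to prevent isomerisation to the allenal. (E)-Crotylboration follows at −78 °C with the diisopinocampheyl(crotyl)borane made from (E)-but-2-ene, KOt-Bu, n-BuLi, the antipode of B-methoxydiisopinocampheylborane that leads to the (3S,4R) adduct, and BF3·OEt2. Oxidative work-up (NaOH, H2O2) returns the route to 6.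

**Further compounds**
F1 | step 10 | tert-butyl 5-[(3S,4S,5R)-5-{[2,4-bis(TBSO)-6-methylbenzoyl]oxy}-2-(TBSO-methyl)-3-hydroxy-4-methylcyclohex-1-en-1-yl]pent-4-ynoate | Cc1cc(O[Si](C)(C)C(C)(C)C)cc(O[Si](C)(C)C(C)(C)C)c1C(=O)O[C@@H]1CC(C#CCCC(=O)OC(C)(C)C)=C(CO[Si](C)(C)C(C)(C)C)[C@@H](O)[C@@H]1C
F2 | step 10 | tert-butyl 5-[(4R,5R)-5-{[2,4-bis(TBSO)-6-methylbenzoyl]oxy}-2-(TBSO-methyl)-4-methyl-3-oxocyclohex-1-en-1-yl]pent-4-ynoate | Cc1cc(O[Si](C)(C)C(C)(C)C)cc(O[Si](C)(C)C(C)(C)C)c1C(=O)O[C@@H]1CC(C#CCCC(=O)OC(C)(C)C)=C(CO[Si](C)(C)C(C)(C)C)C(=O)[C@@H]1C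
F3 | step 10 | tert-butyl 5-[(4R,5R)-5-{[2,4-bis(TBSO)-6-methylbenzoyl]oxy}-2-(hydroxymethyl)-4-methyl-3-oxocyclohex-1-en-1-yl]pent-4-ynoate | Cc1cc(O[Si](C)(C)C(C)(C)C)cc(O[Si](C)(C)C(C)(C)C)c1C(=O)O[C@@H]1CC(C#CCCC(=O)OC(C)(C)C)=C(CO)C(=O)[C@@H]1C
F4 | step 7 | tert-butyl{[(5R,6S)-5-(4-methoxybenzyloxy)-6-methyloct-7-en-2-yn-1-yl]oxy}dimethylsilane (PMB ether of 6) | C=C[C@H](C)[C@H](OCc1ccc(OC)cc1)CC#CCO[Si](C)(C)C(C)(C)C
F5 | step 7 | (2R,3R)-7-(TBSO)-3-(4-methoxybenzyloxy)-2-methylhept-5-ynal | O=C[C@H](C)[C@H](OCc1ccc(OC)cc1)CC#CCO[Si](C)(C)C(C)(C)C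
F6 | step 7 | tert-butyl (E)-5-[(3S,4S,5R)-2-(TBSO-methyl)-3-hydroxy-5-(4-methoxybenzyloxy)-4-methylcyclohex-1-en-1-yl]pent-4-enoate | COc1ccc(CO[C@@H]2CC(/C=C/CCC(=O)OC(C)(C)C)=C(CO[Si](C)(C)C(C)(C)C)[C@@H](O)[C@@H]2C)cc1
F7 | step 7 | tert-butyl (E)-5-[(4R,5R)-2-(TBSO-methyl)-5-(4-methoxybenzyloxy)-4-methyl-3-oxocyclohex-1-en-1-yl]pent-4-enoate | COc1ccc(CO[C@@H]2CC(/C=C/CCC(=O)OC(C)(C)C)=C(CO[Si](C)(C)C(C)(C)C)C(=O)[C@@H]2C)cc1
F8 | step 7 | tert-butyl (E)-5-[(4R,5R)-2-(TBSO-methyl)-5-hydroxy-4-methyl-3-oxocyclohex-1-en-1-yl]pent-4-enoate | O[C@@H]1CC(/C=C/CCC(=O)OC(C)(C)C)=C(CO[Si](C)(C)C(C)(C)C)C(=O)[C@@H]1C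
F9 | step 2 | 5-(TBSO)pent-3-ynal | O=CCC#CCO[Si](C)(C)C(C)(C)C
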